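**Retrosynthetic overview** (bicyclic compounds carry the azulene numbering of the target)

1. The C7 carbinol comes from 1,2-reduction of a C7 enone, and the C4 ester from acylation of a bicyclic γ-hydroxy enone.
2. Key bond C4–C5 closes the seven-membered ring: the enone β-carbon C5, normally an electrophile, is used as a β-acylvinyl anion equivalent (alkenylchromium from a (Z)-β-iodoenone) against the C4 aldehyde, and sets C4.
3. The (Z)-β-iodo-α-methylenone and the aldehyde come from one double Swern oxidation of a triol made by ethynylation of a lactol and copper-catalysed anti-carbomagnesiation/iodination.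
4. The cyclopentane core comes from isopropyl Grignard addition (C3) to a cyclopentanone made by asymmetric conjugate methylation of 3-allylcyclopentenone with formaldehyde trapping (C8a, C3a).
5. Ring order: the five-membered ring is present from the start; the seven-membered ring is closed in step 7 of 9.

Assumption: the target is (3R,3aS,4S,7R,8aR) as drawn, and all numbered reagents are bought. The route is a design with no experimental verification.

**Step 1**
Reactants: 1 3-ethoxycyclopent-2-en-1-one; 2 allylmagnesium bromide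
Product: 4 3-(prop-2-en-1-yl)cyclopent-2-en-1-one, via bromomagnesium alkoxide of 1-allyl-3-ethoxycyclopent-2-en-1-ol 3 (not isolated)
Conditions: allylMgBr (1.2 equiv), THF, 0 °C; then 1 M HCl (aq), 0 °C, 20 min
Reagents that add atoms: allylmagnesium bromide, C=CC[Mg]Br; water, O
Why: 1,2-addition of the Grignard reagent to the vinylogous ester followed by acid-promoted allylic transposition and enol ether hydrolysis (Stork–Danheiser sequence) gives the 3-substituted enone; no stereocentre is formed.

**Step 2**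
Reactants: 4 3-(prop-2-en-1-yl)cyclopent-2-en-1-one; 5 trimethylaluminium; 6 formaldehyde
Product: 8 (2S,3R)-2-(hydroxymethyl)-3-methyl-3-(prop-2-en-1-yl)cyclopentan-1-one, via dimethylaluminium enolate 7 (not isolated)
Conditions: Cu(O2CC4H3S) (copper thiophene-2-carboxylate, 5 mol %), chiral biphenol phosphoramidite ligand carrying a bis[1-(naphthalen-2-yl)ethyl]amino group (10 mol %), Me3Al (1.5 equiv), Et2O, −30 °C; then CH2O (monomeric, in THF), −78 → −30 °C; aq. KNaC4H4O6 work-up
Reagents that add atoms: trimethylaluminium, C[Al](C)C; formaldehyde, C=O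
Why: copper-catalysed asymmetric conjugate addition (ligand enantiomer chosen to give the R quaternary centre, about 85–93 % ee expected for this substrate class) followed by aldol trapping of the regiodefined aluminium enolate anti to the larger allyl group, which places CH2OH cis to the methyl group; selectivity against a methyl/allyl pair will be modest, so the epimerisable C2 centre is equilibrated and the minor epimer removed by chromatography.

**Step 3**
Reactants: 8 (2S,3R)-2-(hydroxymethyl)-3-methyl-3-(prop-2-en-1-yl)cyclopentan-1-one; 9 isopropylmagnesium chloride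
Product: 10 (1R,2S,3R)-2-(hydroxymethyl)-3-methyl-1-(propan-2-yl)-3-(prop-2-en-1-yl)cyclopentan-1-ol
Conditions: iPrMgCl (3 equiv), LaCl3·2LiCl (1.1 equiv), THF, 0 °C; then H2O (NH4Cl buffer)
Reagents that add atoms: isopropylmagnesium chloride, CC(C)[Mg]Cl
Why: lanthanum-promoted Grignard 1,2-addition (suppresses enolisation and β-hydride reduction) takes place on the ketone face anti to the adjacent CH2O–metal substituent, so the tertiary hydroxyl ends up cis to CH2OH and to the ring methyl (1R).

**Step 4**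
Reactants: 10 (1R,2S,3R)-2-(hydroxymethyl)-3-methyl-1-(propan-2-yl)-3-(prop-2-en-1-yl)cyclopentan-1-ol; 11 ozone
Product: 13 (4aR,7R,7aS)-4a-methyl-7-(propan-2-yl)octahydrocyclopenta[c]pyran-3,7-diol (trans-fused lactol; C3 anomers), via secondary ozonide 12 (not isolated)
Conditions: O3, CH2Cl2, −78 °C; then PPh3 (1.5 equiv), −78 °C → rt
Reagents that add atoms: ozone, [O-][O+]=O
Why: ozonolysis with reductive work-up cleaves the only alkene to the aldehyde, which closes onto the primary hydroxyl as a six-membered lactol; both hydroxyls are inert to ozone and no ring stereocentre is touched.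

**Step 5**
Reactants: 13 (4aR,7R,7aS)-4a-methyl-7-(propan-2-yl)octahydrocyclopenta[c]pyran-3,7-diol; 14 ethynylmagnesium bromide; 15 methylmagnesium bromide; 16 iodine
Product: 19 (1R,2S,3R)-3-[(3Z)-2-hydroxy-4-iodo-3-methylbut-3-en-1-yl]-2-(hydroxymethyl)-3-methyl-1-(propan-2-yl)cyclopentan-1-ol (side-chain carbinol epimers), via propargylic bromomagnesium alkoxide 17 (not isolated), via alkenylmagnesium chelate 18 (not isolated)
Conditions: HC≡CMgBr (3.2 equiv), THF, 0 °C → rt, N2 purge; then CuI (0.3 equiv), MeMgBr (5 equiv), THF/Et2O, rt, 16 h; then I2 (6 equiv), −20 °C → rt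
Reagents that add atoms: ethynylmagnesium bromide, C#C[Mg]Br; methylmagnesium bromide, C[Mg]Br; iodine, [I][I]
Why: Grignard addition to the lactol-masked aldehyde gives a propargylic alkoxide that directs copper-catalysed anti-carbomagnesiation (methyl to the proximal alkyne carbon, magnesium to the terminal carbon in a five-membered chelate), and iodinolysis with retention gives the (Z)-iodoalkene with iodine cis to the carbinol carbon; the new carbinol centre is a mixture that is erased in step 6.

**Step 6**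
Reactants: 19 (1R,2S,3R)-3-[(3Z)-2-hydroxy-4-iodo-3-methylbut-3-en-1-yl]-2-(hydroxymethyl)-3-methyl-1-(propan-2-yl)cyclopentan-1-ol
Product: 20 (1R,2R,5R)-2-hydroxy-5-[(3Z)-4-iodo-3-methyl-2-oxobut-3-en-1-yl]-5-methyl-2-(propan-2-yl)cyclopentane-1-carbaldehyde
Conditions: (COCl)2 (4 equiv), DMSO (8 equiv), CH2Cl2, −78 °C; then iPr2NEt (12 equiv), −78 → −20 °C; used crude
Reagents that add atoms: none
Why: Swern oxidation converts the primary and the allylic secondary hydroxyl into alkoxysulfonium ions before any carbonyl exists, so aldehyde and (Z)-β-iodoenone are released together without lactol over-oxidation; the tertiary alcohol is inert and the formyl-bearing centre already has its thermodynamically preferred configuration (cis to OH and methyl).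

**Step 7**
Reactants: 20 (1R,2R,5R)-2-hydroxy-5-[(3Z)-4-iodo-3-methyl-2-oxobut-3-en-1-yl]-5-methyl-2-(propan-2-yl)cyclopentane-1-carbaldehyde
Product: 22 (3R,3aS,4S,8aR)-3,4-dihydroxy-6,8a-dimethyl-3-(propan-2-yl)-2,3,3a,4,8,8a-hexahydroazulen-7(1H)-one, via alkenylchromium dichloride 21 (not isolated)
Conditions: CrCl2 (8 equiv), NiCl2 (2 mol %), degassed DMF, rt, slow addition of 20 (final 0.005 M)
Reagents that add atoms: none
Why: Nozaki–Hiyama–Kishi cyclisation, in which insertion of zerovalent nickel into the C–I bond and transmetalation to trivalent chromium turn the enone β-carbon into a β-acylvinyl anion equivalent that adds to the aldehyde and closes the seven-membered ring (the Z geometry holds chromium cis to the acyl group, as the ring requires); the chromium-bound aldehyde oxygen should take the pseudo-equatorial position of a chair-like transition state, away from the angular methyl, so the new C4–OH is cis to H-3a (4S).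

**Step 8**
Reactants: 22 (3R,3aS,4S,8aR)-3,4-dihydroxy-6,8a-dimethyl-3-(propan-2-yl)-2,3,3a,4,8,8a-hexahydroazulen-7(1H)-one; 23 4-methoxybenzoyl chloride
Product: 24 (3R,3aS,4S,8aR)-3-hydroxy-6,8a-dimethyl-7-oxo-3-(propan-2-yl)-1,2,3,3a,4,7,8,8a-octahydroazulen-4-yl 4-methoxybenzoate
Conditions: 4-MeOC6H4COCl (2 equiv), Et3N (3 equiv), DMAP (0.3 equiv), CH2Cl2, 0 °C → rt
Reagents that add atoms: 4-methoxybenzoyl chloride, COc1ccc(cc1)C(Cl)=O
Why: DMAP-catalysed acylation is selective for the secondary allylic hydroxyl because the tertiary C3 hydroxyl is too hindered to react; C4 keeps its configuration.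

**Step 9**
Reactants: 24 (3R,3aS,4S,8aR)-3-hydroxy-6,8a-dimethyl-7-oxo-3-(propan-2-yl)-1,2,3,3a,4,7,8,8a-octahydroazulen-4-yl 4-methoxybenzoate
Product: 25 (3R,3aS,4S,7R,8aR)-3,7-dihydroxy-6,8a-dimethyl-3-(propan-2-yl)-1,2,3,3a,4,7,8,8a-octahydroazulen-4-yl 4-methoxybenzoate
Conditions: NaBH4 (1.5 equiv), CeCl3·7H2O (1.5 equiv), MeOH, −78 °C
Reagents that add atoms: none
Why: Luche 1,2-reduction of the enone, with hydride expected to reach the C7 carbonyl from the face opposite the pseudo-axial angular C8a methyl (1,3-related to C7), giving the 7R alcohol with hydroxyl cis to that methyl while ester and alkene are untouched.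

**Compound list**

1 | 3-ethoxycyclopent-2-en-1-one | CCOC1=CC(=O)CC1 | starting material
2 | allylmagnesium bromide | C=CC[Mg]Br | starting material
3 | bromomagnesium alkoxide of 1-allyl-3-ethoxycyclopent-2-en-1-ol | CCOC1=CC(CC=C)(O[Mg]Br)CC1 | intermediate
4 | 3-(prop-2-en-1-yl)cyclopent-2-en-1-one | C=CCC1=CC(=O)CC1 | intermediate
5 | trimethylaluminium | C[Al](C)C | starting material
6 | formaldehyde | C=O | starting material
7 | dimethyl{[(3R)-3-methyl-3-(prop-2-en-1-yl)cyclopent-1-en-1-yl]oxy}alumane (aluminium enolate) | C[Al](C)OC1=C[C@@](C)(CC=C)CC1 | intermediate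
8 | (2S,3R)-2-(hydroxymethyl)-3-methyl-3-(prop-2-en-1-yl)cyclopentan-1-one | OC[C@H]1C(=O)CC[C@]1(C)CC=C | intermediate
9 | isopropylmagnesium chloride | CC(C)[Mg]Cl | starting material
10 | (1R,2S,3R)-2-(hydroxymethyl)-3-methyl-1-(propan-2-yl)-3-(prop-2-en-1-yl)cyclopentan-1-ol | OC[C@H]1[C@](O)(C(C)C)CC[C@]1(C)CC=C | intermediate
11 | ozone | [O-][O+]=O | starting material
12 | secondary ozonide (1,2,4-trioxolane) of 10 | OC[C@H]1[C@](O)(C(C)C)CC[C@]1(C)CC1OCOO1 | intermediate
13 | (4aR,7R,7aS)-4a-methyl-7-(propan-2-yl)octahydrocyclopenta[c]pyran-3,7-diol (trans-fused lactol, anomers; 7-OH cis to the 4a-methyl) | OC1OC[C@H]2[C@](O)(C(C)C)CC[C@]2(C)C1 | intermediate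
14 | ethynylmagnesium bromide | C#C[Mg]Br | starting material
15 | methylmagnesium bromide | C[Mg]Br | starting material
16 | iodine | [I][I] | starting material
17 | (1R,2S,3R)-3-(2-hydroxybut-3-yn-1-yl)-2-(hydroxymethyl)-3-methyl-1-(propan-2-yl)cyclopentan-1-ol, present as its bromomagnesium alkoxide (drawn protonated) | OC[C@H]1[C@](O)(C(C)C)CC[C@]1(C)CC(O)C#C | intermediate
18 | five-membered oxamagnesacycle formed by methyl-magnesium addition across the alkyne of 17 (other hydroxyls drawn protonated) | OC[C@H]1[C@](O)(C(C)C)CC[C@]1(C)CC1O[Mg]C=C1C | intermediate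
19 | (1R,2S,3R)-3-[(3Z)-2-hydroxy-4-iodo-3-methylbut-3-en-1-yl]-2-(hydroxymethyl)-3-methyl-1-(propan-2-yl)cyclopentan-1-ol | OC[C@H]1[C@](O)(C(C)C)CC[C@]1(C)CC(O)/C(C)=C\I | intermediate
20 | (1R,2R,5R)-2-hydroxy-5-[(3Z)-4-iodo-3-methyl-2-oxobut-3-en-1-yl]-5-methyl-2-(propan-2-yl)cyclopentane-1-carbaldehyde | O=C[C@H]1[C@](O)(C(C)C)CC[C@]1(C)CC(=O)/C(C)=C\I | intermediate
21 | (Z)-alkenylchromium dichloride derived from 20 (Cr in place of I) | O=C[C@H]1[C@](O)(C(C)C)CC[C@]1(C)CC(=O)/C(C)=C\[Cr](Cl)Cl | intermediate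
22 | (3R,3aS,4S,8aR)-3,4-dihydroxy-6,8a-dimethyl-3-(propan-2-yl)-2,3,3a,4,8,8a-hexahydroazulen-7(1H)-one | O[C@H]1C=C(C)C(=O)C[C@@]2(C)CC[C@@](O)(C(C)C)[C@H]12 | intermediate
23 | 4-methoxybenzoyl chloride | COc1ccc(cc1)C(Cl)=O | starting material
24 | (3R,3aS,4S,8aR)-3-hydroxy-6,8a-dimethyl-7-oxo-3-(propan-2-yl)-1,2,3,3a,4,7,8,8a-octahydroazulen-4-yl 4-methoxybenzoate | COc1ccc(C(=O)O[C@H]2C=C(C)C(=O)C[C@@]3(C)CC[C@@](O)(C(C)C)[C@H]23)cc1 | intermediate
25 | (3R,3aS,4S,7R,8aR)-3,7-dihydroxy-6,8a-dimethyl-3-(propan-2-yl)-1,2,3,3a,4,7,8,8a-octahydroazulen-4-yl 4-methoxybenzoate | COc1ccc(C(=O)O[C@H]2C=C(C)[C@H](O)C[C@@]3(C)CC[C@@](O)(C(C)C)[C@H]23)cc1 | target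

**Totals**

Total step count: 9. Longest linear sequence: 9 steps (fully linear from 1).

**Steps most likely to fail, with fallbacks**

Step 7 (chromium-mediated ring closure). A seven-membered closure through a β-acylvinylchromium species is the least precedented operation, and the C4 configuration rests on a transition-state argument. If the closure gives mainly the C4 epimer, the fallback sets out from 20: the epimeric hydroxy enone (3R,3aS,4R,8aR)-3,4-dihydroxy-6,8a-dimethyl-3-(propan-2-yl)-2,3,3a,4,8,8a-hexahydroazulen-7(1H)-one F1 is esterified under Mitsunobu conditions (4-methoxybenzoic acid, PPh3, DIAD, THF). The ester is then installed by SN2 inversion at C4 instead of by acylation with retention, and the route is rejoined at 24. If no ring closure occurs at all, the step 5 fallback below also bypasses this step.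

Step 5 (one-pot ethynylation, carbomagnesiation, iodination on a polyol). If this fails, the alkenyl iodide is abandoned and the same C4–C5 bond is made by ketyl umpolung, setting out from 13. Isopropenylmagnesium bromide gives (1R,2S,3R)-3-(2-hydroxy-3-methylbut-3-en-1-yl)-2-(hydroxymethyl)-3-methyl-1-(propan-2-yl)cyclopentan-1-ol F2. Double Swern oxidation gives (1R,2R,5R)-2-hydroxy-5-methyl-5-(3-methyl-2-oxobut-3-en-1-yl)-2-(propan-2-yl)cyclopentane-1-carbaldehyde F3. SmI2 (THF/MeOH, 0 °C) reduces the aldehyde to a ketyl radical that adds 7-endo to the enone β-carbon, giving (3R,3aS,4S,8aR)-3,4-dihydroxy-6,8a-dimethyl-3-(propan-2-yl)octahydroazulen-7(1H)-one F4 (C6 epimers). Acylation with 23 gives (3R,3aS,4S,8aR)-3-hydroxy-6,8a-dimethyl-7-oxo-3-(propan-2-yl)decahydroazulen-4-yl 4-methoxybenzoate F5. Dehydrogenation with 2-iodoxybenzoic acid (DMSO, 70 °C) can only introduce the C5–C6 double bond, because C8a carries no hydrogen, and the route is rejoined at 24.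

Step 9 (facial selectivity of the enone reduction). If hydride attacks from the other face, the fallback sets out from 24: the epimer (3R,3aS,4S,7S,8aR)-3,7-dihydroxy-6,8a-dimethyl-3-(propan-2-yl)-1,2,3,3a,4,7,8,8a-octahydroazulen-4-yl 4-methoxybenzoate F6 is inverted by Mitsunobu reaction with chloroacetic acid (PPh3, DIAD) to (3R,3aS,4S,7R,8aR)-7-[(chloroacetyl)oxy]-3-hydroxy-6,8a-dimethyl-3-(propan-2-yl)-1,2,3,3a,4,7,8,8a-octahydroazulen-4-yl 4-methoxybenzoate F7. The chloroacetyl group is then removed with thiourea (NaHCO3, EtOH) without touching the 4-methoxybenzoate, arriving at 25.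

**Further compounds**

F1 | step 7 | (3R,3aS,4R,8aR)-3,4-dihydroxy-6,8a-dimethyl-3-(propan-2-yl)-2,3,3a,4,8,8a-hexahydroazulen-7(1H)-one | O[C@@H]1C=C(C)C(=O)C[C@@]2(C)CC[C@@](O)(C(C)C)[C@H]12
F2 | step 5 | (1R,2S,3R)-3-(2-hydroxy-3-methylbut-3-en-1-yl)-2-(hydroxymethyl)-3-methyl-1-(propan-2-yl)cyclopentan-1-ol | OC[C@H]1[C@](O)(C(C)C)CC[C@]1(C)CC(O)C(C)=C
F3 | step 5 | (1R,2R,5R)-2-hydroxy-5-methyl-5-(3-methyl-2-oxobut-3-en-1-yl)-2-(propan-2-yl)cyclopentane-1-carbaldehyde | O=C[C@H]1[C@](O)(C(C)C)CC[C@]1(C)CC(=O)C(C)=C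
F4 | step 5 | (3R,3aS,4S,8aR)-3,4-dihydroxy-6,8a-dimethyl-3-(propan-2-yl)octahydroazulen-7(1H)-one | O[C@H]1CC(C)C(=O)C[C@@]2(C)CC[C@@](O)(C(C)C)[C@H]12
F5 | step 5 | (3R,3aS,4S,8aR)-3-hydroxy-6,8a-dimethyl-7-oxo-3-(propan-2-yl)decahydroazulen-4-yl 4-methoxybenzoate | COc1ccc(C(=O)O[C@H]2CC(C)C(=O)C[C@@]3(C)CC[C@@](O)(C(C)C)[C@H]23)cc1
F6 | step 9 | (3R,3aS,4S,7S,8aR)-3,7-dihydroxy-6,8a-dimethyl-3-(propan-2-yl)-1,2,3,3a,4,7,8,8a-octahydroazulen-4-yl 4-methoxybenzoate | COc1ccc(C(=O)O[C@H]2C=C(C)[C@@H](O)C[C@@]3(C)CC[C@@](O)(C(C)C)[C@H]23)cc1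
F7 | step 9 | (3R,3aS,4S,7R,8aR)-7-[(chloroacetyl)oxy]-3-hydroxy-6,8a-dimethyl-3-(propan-2-yl)-1,2,3,3a,4,7,8,8a-octahydroazulen-4-yl 4-methoxybenzoate | COc1ccc(C(=O)O[C@H]2C=C(C)[C@H](OC(=O)CCl)C[C@@]3(C)CC[C@@](O)(C(C)C)[C@H]23)cc1
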